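Target in the south run grew steadily, from 3.9 % at 1.00 min to 8.0 % at 2.50 min, but the quick number you asked for comes easier from what has not become target. Call that the pool: starting material and dormant form, which turn into each other and together make up the charge not yet converted.

common to all: starting material 0.012 M; gas 0.38 mM (held)

|  | second substrate | third substrate | remark | time |
|---|---|---|---|---|
| south | 0.012 M | 0.018 M | run made earlier |  |
| grey | 0.0120 M | 0.0120 M |  | 12 min |
| violet | 0.0160 M | 0.0120 M |  | 12 min |

south run (percent of the starting material charged)

| time / min | target / % | starting material / % |
|---|---|---|
| 0.167 | 1.1 | 91.3 |
| 0.333 | 0.8 | 83.3 |
| 0.667 | 2.8 | 69.4 |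
| 1.00 | 3.9 | 58.3 |
| 1.33 | 4.9 | 49.5 |
| 2.00 | 6.8 | 37.7 |
| 2.50 | 8.0 | 32.1 |

(standard deviation of a reading: 0.5 percentage points)

- at the start none of reagent is dissolved
- reactions considered so far: starting material + reagent -> target; second substrate + reagent -> second product; third substrate + reagent -> third product; gas <-> reagent; second substrate -> decomposition product; starting material <-> dormant form
- a reading of starting material is of its free form alone

* which of these there is most of at the end, counted by the starting material in it, grey (starting material / target)
* which of these there is most of at the end, counted by the starting material in it, violet (starting material / target)
* how much there is at the end of the one of these that leads, in percent of the starting material charged: grey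
* how much there is at the end of the one of these that leads, in percent of the starting material charged: violet

Between those two readings the south pool shrank from 96.1 % to 92.0 %, which gives 0.0291 min⁻¹. This is the pool loss constant, the natural logarithm of the ratio of two pool amounts divided by the time between them, an average over that stretch, and as a reading it carries the scatter of both.

Taken over unchanged to grey, whose third substrate is 0.0120 M against 0.018 M, it leaves 70.6 % of the pool after 12 min, so this reckoning puts target at 29.4 %. Starting material was 60.7 % of the south pool at the first of those readings and 34.9 % at the last. Even at that last share, grey's free starting material comes to 24.6 %, less than target. Violet carries 0.0160 M of second substrate against 0.0120 M, and second substrate also consumes reagent, so this reckoning puts violet's target below grey's, still leading, without a figure.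

The forecast, working on “the free quarter of the pool”, names target in both flasks, at 27 % in grey, lower than the figure above, and 25 % in violet.

Grey ends with target 28.2 % and starting material 11.3 %, violet with target 22.8 % and starting material 12.9 %, so the forecast holds.

    starting material + reagent → target (k = 22.0 L mol⁻¹ s⁻¹)
    second substrate + reagent → second product (k = 44.0 L mol⁻¹ s⁻¹)
    third substrate + reagent → third product (k = 4.10 L mol⁻¹ s⁻¹)
    gas ⇌ reagent, rate k4*(csat - [reagent]) (kL = 0.0870 s⁻¹)
    second substrate → decomposition product (k = 2.80 × 10⁻⁶ s⁻¹)
    starting material ⇌ dormant form (K = 4.00, k = 0.00880 s⁻¹)

In grey, starting material and dormant form relax with a half-life of 1.05 min, shorter than the 6.7 min that target formation gives starting material at 5.28 min. Grey's result reads back as a pool loss constant of 0.0276 min⁻¹, an average over its 12 min. Violet's target has moved 6 points at 0.0222 M of second substrate, the other amounts and the time held, or at 9.14 min, all amounts held, and a violet run found to stand at either setting would part from the forecast's 25 %. For grey read at 3.0 min, the south constant gives target 8.36 %; the flask holds 8.94 %.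

(The runs were computed from invented constants; scatter was added.)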